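Ring B is cut at C4–C5: its C5 methyl carbinol is β to the C3 oxygen, so a C3 enolate equivalent can close the six-membered ring onto a C5 methyl ketone. In one operation the BF3-promoted, non-chelated Mukaiyama aldol of an acyclic silyl enol ether forms C4–C5, closes ring B and relays the single C6 carbinol stereocenter to C5 (5,6-trans diol); a hydroxyl-directed reduction then relays C5 to C3. The precursor is an (R)-α-trimethylsilyloxy methyl ketone bearing an E-2-silylvinyl group at C6 and, across the C1 gem-dimethyl carbon, a terminal TBS enol ether. Stille couplings then attach the bromobutenolide polyene carrying ring A.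

Key step: step 9

Remark on numbering: ring B carries carotenoid numbers throughout (C1 gem-dimethyl carbon, C3 and C5 carbinol carbons, C6 alkenyl carbinol carbon, C4 between C3 and C5).
Assumption: (4R,6R)-4-hydroxy-2,2,6-trimethylcyclohexanone (23) and 3-bromofuran-2(5H)-one (37) are treated as purchasable; otherwise each is one or two routine steps from 4-oxoisophorone or furan-2(5H)-one.

**Ring B (steps 1–12)**

Step 1
Reactants: 1 methyl 3-methyl-2-oxobutanoate; 2 3-bromo-2-methylprop-1-ene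
Product: 4 methyl 3,3,5-trimethyl-2-oxohex-5-enoate, via lithium enolate 3 (not isolated)
Conditions: LiN(SiMe3)2, THF, −78 °C; 2, −78 °C → rt; then PhMe, 110 °C
Reagents that add atoms: none
Why: Enolate C-alkylation of the only α-position with a reactive allylic bromide builds the C1 quaternary carbon, and any O-allylated material should converge on 4 by Claisen rearrangement during the final heating.

Step 2
Reactants: 4 methyl 3,3,5-trimethyl-2-oxohex-5-enoate; 5 ethynyltrimethylsilane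
Product: 6 methyl (2S)-2-hydroxy-3,3,5-trimethyl-2-[(trimethylsilyl)ethynyl]hex-5-enoate
Conditions: Zn(OTf)2 (20 mol %), threo-2-(dimethylamino)-1-(4-nitrophenyl)-3-(tert-butyldimethylsilyloxy)propan-1-ol (22 mol %; the enantiomer that gives (2S)-6, chosen by trial), Et3N (30 mol %), PhMe, 70 °C
Reagents that add atoms: none
Why: Catalytic enantioselective alkynylation of an α-keto ester, in which the amino-alkoxide-bound alkynylzinc species adds to one face of the activated, non-enolisable ketone and so sets the C6 carbinol (2S), while the masked ketone (a 1,1-disubstituted alkene) cannot cyclise onto C6.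

Step 3
Reactants: 6 methyl (2S)-2-hydroxy-3,3,5-trimethyl-2-[(trimethylsilyl)ethynyl]hex-5-enoate
Product: 7 methyl (2S)-2-ethynyl-2-hydroxy-3,3,5-trimethylhex-5-enoate
Conditions: K2CO3 (cat.), MeOH, 0 °C → rt
Reagents that add atoms: none
Why: Base-catalysed methanolysis of the C(sp)–Si bond (protodesilylation) leaves the methyl ester, the alkene and the tertiary carbinol untouched.

Step 4
Reactants: 7 methyl (2S)-2-ethynyl-2-hydroxy-3,3,5-trimethylhex-5-enoate
Product: 8 methyl (2S)-2-ethynyl-3,3,5-trimethyl-2-[(trimethylsilyl)oxy]hex-5-enoate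
Conditions: Me3SiOTf, 2,6-lutidine, CH2Cl2, −78 → 0 °C
Reagents that add atoms: trimethylsilyl trifluoromethanesulfonate, C[Si](C)(C)OS(=O)(=O)C(F)(F)F
Why: O-Silylation with a silyl triflate and a hindered pyridine base caps the congested tertiary alcohol and provides the non-chelating C6 oxygen substituent that the key step needs.

Step 5
Reactants: 8 methyl (2S)-2-ethynyl-3,3,5-trimethyl-2-[(trimethylsilyl)oxy]hex-5-enoate
Product: 10 methyl (2S)-2-ethynyl-3,3-dimethyl-5-oxo-2-[(trimethylsilyl)oxy]hexanoate, via ozonide 9 (not isolated)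
Conditions: O3, CH2Cl2, −78 °C (indicator dye end point); then PPh3, −78 °C → rt
Reagents that add atoms: ozone, [O-][O+]=O
Why: Ozonolysis with reductive work-up, in which the electron-rich 1,1-disubstituted alkene reacts far faster than the terminal alkyne, unmasks the C3 methyl ketone, which cannot form a hemiketal because the C6 oxygen is silylated.

Step 6
Reactants: 10 methyl (2S)-2-ethynyl-3,3-dimethyl-5-oxo-2-[(trimethylsilyl)oxy]hexanoate; 11 triethylsilane
Product: 12 methyl (2R)-3,3-dimethyl-5-oxo-2-[(E)-2-(triethylsilyl)ethenyl]-2-[(trimethylsilyl)oxy]hexanoate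
Conditions: PtCl2 (5 mol %), XPhos (10 mol %), THF, 50 °C
Reagents that add atoms: none
Why: PtCl2-catalysed hydrosilylation of a terminal alkyne adds H and Si syn with silicon at the unhindered terminus, the quaternary propargylic centre and the bulky phosphine enforcing the E-β-vinylsilane, while ketone and ester are inert.

Step 7
Reactants: 12 methyl (2R)-3,3-dimethyl-5-oxo-2-[(E)-2-(triethylsilyl)ethenyl]-2-[(trimethylsilyl)oxy]hexanoate
Product: 14 methyl (2R)-5-[(tert-butyldimethylsilyl)oxy]-3,3-dimethyl-2-[(E)-2-(triethylsilyl)ethenyl]-2-[(trimethylsilyl)oxy]hex-5-enoate, via lithium enolate 13 (not isolated)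
Conditions: LiN(iPr)2, THF, −78 °C; t-BuMe2SiOTf, −78 → −40 °C
Reagents that add atoms: tert-butyldimethylsilyl trifluoromethanesulfonate, CC(C)(C)[Si](C)(C)OS(=O)(=O)C(F)(F)F
Why: Kinetic enolate formation and O-silylation, in which the amide base takes a methyl proton and not one of the neopentyl CH2, the ester has no α-hydrogen, and cold trapping should outrun Claisen-type attack of the enolate on the shielded ester.

Step 8
Reactants: 14 methyl (2R)-5-[(tert-butyldimethylsilyl)oxy]-3,3-dimethyl-2-[(E)-2-(triethylsilyl)ethenyl]-2-[(trimethylsilyl)oxy]hex-5-enoate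
Product: 16 (3R)-6-[(tert-butyldimethylsilyl)oxy]-4,4-dimethyl-3-[(E)-2-(triethylsilyl)ethenyl]-3-[(trimethylsilyl)oxy]hept-6-en-2-one, via α-silyl ketone lithium enolate 15 (not isolated)
Conditions: Me3SiCH2Li (2.5 equiv), pentane/THF, −78 → 0 °C; then MeOH, 0 °C; aq. NH4Cl
Reagents that add atoms: (trimethylsilyl)methyllithium, [Li]C[Si](C)(C)C
Why: Acylation of an α-silyl carbanion (ester to methyl ketone), in which the reagent, known to add to very hindered carbonyl groups, gives an α-silyl ketone that is at once deprotonated to 15 and so shielded from a second addition before methanol cleaves the C–Si bond, while the TBS enol ether resists alkyllithiums in the cold.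

Step 9
Reactants: 16 (3R)-6-[(tert-butyldimethylsilyl)oxy]-4,4-dimethyl-3-[(E)-2-(triethylsilyl)ethenyl]-3-[(trimethylsilyl)oxy]hept-6-en-2-one
Product: 18 (3R,4R)-3-hydroxy-3,5,5-trimethyl-4-[(E)-2-(triethylsilyl)ethenyl]-4-[(trimethylsilyl)oxy]cyclohexan-1-one, via difluoroboron aldolate 17 (not isolated)
Conditions: BF3·OEt2 (1.5 equiv), CH2Cl2, −78 °C; aq. NaHCO3
Reagents that add atoms: none
Why: BF3 binds the C5 carbonyl oxygen, the CH2 terminus of the silyl enol ether (C4) adds to C5, and fluoride transfer from boron removes the TBS group from the oxocarbenium ion, leaving the C3 ketone and aldolate 17, which is hydrolysed on work-up. The closest known reaction type is the intramolecular Mukaiyama aldol addition to an α-silyloxy ketone under a monodentate Lewis acid. Ring B closes in the 6-(enolendo)-exo-trig mode (C3 and C4 of the enol ether both end up inside the ring) through a chair-like array. The new C5 stereocenter is controlled by C6: because BF3 cannot bridge to the silyl ether, the C5=O and C6–O dipoles align anti (Cornforth-type), which in the chair puts both oxygens axial and the C5 methyl and C6 alkenyl groups equatorial and also keeps the C5 methyl clear of the axial C1 methyl. The step needs the 5,6-trans diol (5R, methyl trans to alkenyl) and exclusive C4–C5 bonding; the first is secured by the non-chelating acid, the silylated C6 oxygen and the larger equatorial demand of the alkenyl group, the second by having installed the only enol ether at C3 while C5 was still an ester.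

Step 10
Reactants: 18 (3R,4R)-3-hydroxy-3,5,5-trimethyl-4-[(E)-2-(triethylsilyl)ethenyl]-4-[(trimethylsilyl)oxy]cyclohexan-1-one
Product: 20 (1S,3R,4R)-3,5,5-trimethyl-4-[(E)-2-(triethylsilyl)ethenyl]-4-[(trimethylsilyl)oxy]cyclohexane-1,3-diol, via diacetoxyboryl ether 19 (not isolated)
Conditions: Me4NBH(OAc)3, MeCN/AcOH, −35 → −20 °C; aq. potassium sodium tartrate
Reagents that add atoms: none
Why: Hydroxyl-directed triacetoxyborohydride reduction (Evans–Saksena type), in which the axial C5 hydroxyl exchanges onto boron and delivers hydride to its own face of the C3 carbonyl, sets the equatorial C3 carbinol (S) anti to the C5 hydroxyl.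

Step 11
Reactants: 20 (1S,3R,4R)-3,5,5-trimethyl-4-[(E)-2-(triethylsilyl)ethenyl]-4-[(trimethylsilyl)oxy]cyclohexane-1,3-diol
Product: 21 (1S,3R,4R)-4-[(E)-2-iodoethenyl]-3,5,5-trimethyl-4-[(trimethylsilyl)oxy]cyclohexane-1,3-diol
Conditions: N-iodosuccinimide, 2,6-lutidine, (CF3)2CHOH, 0 °C
Reagents that add atoms: N-iodosuccinimide, O=C1CCC(=O)N1I
Why: Iododesilylation of a vinylsilane proceeds by iodonium attack at the silicon-bearing carbon and loss of silicon from the β-silyl cation with retention of the E geometry, the fluorinated alcohol accelerating the ipso substitution.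

Step 12
Reactants: 21 (1S,3R,4R)-4-[(E)-2-iodoethenyl]-3,5,5-trimethyl-4-[(trimethylsilyl)oxy]cyclohexane-1,3-diol
Product: 22 (1S,3R,4R)-3,5,5-trimethyl-4-[(trimethylsilyl)oxy]-4-[(E)-2-(trimethylstannyl)ethenyl]cyclohexane-1,3-diol
Conditions: Pd(PPh3)4 (5 mol %), Me3SnSnMe3, THF, 65 °C
Reagents that add atoms: hexamethylditin, C[Sn](C)(C)[Sn](C)(C)C
Why: Pd(PPh3)4-catalysed stannylation of an alkenyl iodide with a distannane (oxidative addition, Sn–Sn transmetalation, reductive elimination) retains the alkene geometry and tolerates free hydroxyl groups.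

**Ring A and polyene (steps 13–18)**

Step 13
Reactants: 23 (4R,6R)-4-hydroxy-2,2,6-trimethylcyclohexan-1-one
Product: 24 (4R,6R)-2,2,6-trimethyl-4-[(triethylsilyl)oxy]cyclohexan-1-one
Conditions: Et3SiCl, imidazole, CH2Cl2, 0 °C → rt
Reagents that add atoms: chlorotriethylsilane, CC[Si](Cl)(CC)CC
Why: Silyl ether formation protects the secondary hydroxyl for the enolate chemistry that follows and is chosen to fall off under the mild final fluoride treatment.

Step 14
Reactants: 24 (4R,6R)-2,2,6-trimethyl-4-[(triethylsilyl)oxy]cyclohexan-1-one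
Product: 26 (4R)-2,6,6-trimethyl-4-[(triethylsilyl)oxy]cyclohex-1-en-1-yl trifluoromethanesulfonate, via lithium enolate 25 (not isolated)
Conditions: LiN(iPr)2, THF, −78 → 0 °C; PhNTf2, 0 °C → rt; aq. NH4Cl
Reagents that add atoms: N-phenylbis(trifluoromethanesulfonimide), O=S(=O)(N(c1ccccc1)S(=O)(=O)C(F)(F)F)C(F)(F)F
Why: Enol triflate formation is regiospecific because only C6 carries an α-hydrogen, so the tetrasubstituted enolate 25 is O-triflated, erasing the C6 stereocenter and leaving C4 (R) untouched.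

Step 15
Reactants: 26 (4R)-2,6,6-trimethyl-4-[(triethylsilyl)oxy]cyclohex-1-en-1-yl trifluoromethanesulfonate; 27 (2E)-3-methylpent-2-en-4-yn-1-ol
Product: 28 (2E)-3-methyl-5-{(4R)-2,6,6-trimethyl-4-[(triethylsilyl)oxy]cyclohex-1-en-1-yl}pent-2-en-4-yn-1-ol
Conditions: Pd(PPh3)4 (5 mol %), CuI (10 mol %), Et3N, DMF, 50 °C
Reagents that add atoms: none
Why: Sonogashira coupling of an enol triflate with a terminal enyne forms the ring A–alkyne bond with retention of the E alkene and tolerates the free allylic alcohol.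

Step 16
Reactants: 28 (2E)-3-methyl-5-{(4R)-2,6,6-trimethyl-4-[(triethylsilyl)oxy]cyclohex-1-en-1-yl}pent-2-en-4-yn-1-ol
Product: 29 (2E)-3-methyl-5-{(4R)-2,6,6-trimethyl-4-[(triethylsilyl)oxy]cyclohex-1-en-1-yl}pent-2-en-4-ynal
Conditions: MnO2, CH2Cl2, rt
Reagents that add atoms: none
Why: Allylic oxidation with activated MnO2 is selective for the primary allylic alcohol and stops at the aldehyde.

Step 17
Reactants: 29 (2E)-3-methyl-5-{(4R)-2,6,6-trimethyl-4-[(triethylsilyl)oxy]cyclohex-1-en-1-yl}pent-2-en-4-ynal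
Product: 30 triethyl{[(1R)-4-[(3E,5E)-6-iodo-3-methylhexa-3,5-dien-1-yn-1-yl]-3,5,5-trimethylcyclohex-3-en-1-yl]oxy}silane
Conditions: CrCl2, CHI3, THF/1,4-dioxane, 0 °C → rt
Reagents that add atoms: iodoform, IC(I)I
Why: Takai olefination, in which the gem-dichromium carbenoid from CHI3 adds to the aldehyde and eliminates anti, gives the E-alkenyl iodide.

Step 18
Reactants: 30 triethyl{[(1R)-4-[(3E,5E)-6-iodo-3-methylhexa-3,5-dien-1-yn-1-yl]-3,5,5-trimethylcyclohex-3-en-1-yl]oxy}silane; 31 (E)-1,2-bis(tributylstannyl)ethene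
Product: 32 tributyl[(1E,3E,5E)-6-methyl-8-{(4R)-2,6,6-trimethyl-4-[(triethylsilyl)oxy]cyclohex-1-en-1-yl}octa-1,3,5-trien-7-yn-1-yl]stannane
Conditions: Pd2(dba)3 (2.5 mol %), AsPh3 (20 mol %), NMP, rt, dark; 31 in threefold excess
Reagents that add atoms: none
Why: Stille coupling with an excess of the bis-stannane should give mono-coupling with retention at both alkenes and keep one stannyl group for the next coupling.

**Central butenolide (steps 19–21)**

Step 19
Reactants: 33 prop-2-yn-1-ol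
Product: 35 (2E)-3-iodo-2-methylprop-2-en-1-ol, via alkenylalane 34 (not isolated)
Conditions: AlMe3 (3 equiv), Cp2ZrCl2 (25 mol %), CH2Cl2, 0 °C → rt; then I2, THF, −30 → 0 °C; aq. K2CO3
Reagents that add atoms: trimethylaluminium, C[Al](C)C; iodine, II
Why: Cp2ZrCl2-catalysed carboalumination (Negishi) adds methyl and aluminium syn across the alkyne with methyl on the internal carbon, and iodinolysis of 34 with retention gives the E iodide.

Step 20
Reactants: 35 (2E)-3-iodo-2-methylprop-2-en-1-ol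
Product: 36 (2E)-3-iodo-2-methylprop-2-enal
Conditions: MnO2, CH2Cl2, rt, dark; used as a solution
Reagents that add atoms: none
Why: Allylic oxidation with activated MnO2 gives the volatile enal without touching the alkenyl iodide.

Step 21
Reactants: 36 (2E)-3-iodo-2-methylprop-2-enal; 37 3-bromofuran-2(5H)-one
Product: 40 (5Z)-3-bromo-5-[(2E)-3-iodo-2-methylprop-2-en-1-ylidene]furan-2(5H)-one, via silyloxyfuran 38 (not isolated), via silyl aldol adduct 39 (not isolated)
Conditions: t-BuMe2SiOTf, iPr2NEt, CH2Cl2, −78 °C → rt; then DBU, rt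
Reagents that add atoms: none
Why: Vinylogous Mukaiyama aldol condensation, in which furan 38 adds through C5 to the silyl-activated aldehyde and base-induced loss of silanolate from 39 gives the thermodynamically preferred Z ylidenebutenolide, whose chain lies syn to the ring oxygen and away from the C4 hydrogen.

**Assembly (steps 22–24)**

Step 22
Reactants: 32 tributyl[(1E,3E,5E)-6-methyl-8-{(4R)-2,6,6-trimethyl-4-[(triethylsilyl)oxy]cyclohex-1-en-1-yl}octa-1,3,5-trien-7-yn-1-yl]stannane; 40 (5Z)-3-bromo-5-[(2E)-3-iodo-2-methylprop-2-en-1-ylidene]furan-2(5H)-one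
Product: 41 (5Z)-3-bromo-5-[(2E,4E,6E,8E)-2,9-dimethyl-11-{(4R)-2,6,6-trimethyl-4-[(triethylsilyl)oxy]cyclohex-1-en-1-yl}undeca-2,4,6,8-tetraen-10-yn-1-ylidene]furan-2(5H)-one
Conditions: Pd2(dba)3 (2.5 mol %), AsPh3 (20 mol %), NMP, rt, dark
Reagents that add atoms: none
Why: Stille coupling chemoselective for the alkenyl iodide, which should undergo oxidative addition much faster than the α-bromo lactone at room temperature, joins the polyene with retention of every alkene geometry.

Step 23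
Reactants: 22 (1S,3R,4R)-3,5,5-trimethyl-4-[(trimethylsilyl)oxy]-4-[(E)-2-(trimethylstannyl)ethenyl]cyclohexane-1,3-diol; 41 (5Z)-3-bromo-5-[(2E,4E,6E,8E)-2,9-dimethyl-11-{(4R)-2,6,6-trimethyl-4-[(triethylsilyl)oxy]cyclohex-1-en-1-yl}undeca-2,4,6,8-tetraen-10-yn-1-ylidene]furan-2(5H)-one
Product: 42 (5Z)-5-[(2E,4E,6E,8E)-2,9-dimethyl-11-{(4R)-2,6,6-trimethyl-4-[(triethylsilyl)oxy]cyclohex-1-en-1-yl}undeca-2,4,6,8-tetraen-10-yn-1-ylidene]-3-[(E)-2-{(1R,2R,4S)-2,4-dihydroxy-2,6,6-trimethyl-1-[(trimethylsilyl)oxy]cyclohexyl}ethenyl]furan-2(5H)-one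
Conditions: Pd2(dba)3 (5 mol %), AsPh3 (40 mol %), NMP, 40 °C, dark
Reagents that add atoms: none
Why: Stille coupling of an α-bromobutenolide with an alkenylstannane, a pairing with precedent among carotenoid butenolides, joins ring B to the lactone with retention of the E geometry and tolerance of the free diol.

Step 24
Reactants: 42 the C6 trimethylsilyl, ring A triethylsilyl bis-ether of the target
Product: 43 (5Z)-5-[(2E,4E,6E,8E)-11-[(4R)-4-hydroxy-2,6,6-trimethylcyclohex-1-en-1-yl]-2,9-dimethylundeca-2,4,6,8-tetraen-10-yn-1-ylidene]-3-[(E)-2-[(1R,2R,4S)-1,2,4-trihydroxy-2,6,6-trimethylcyclohexyl]ethenyl]furan-2(5H)-one (CNP0163979.1)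
Conditions: HF·pyridine, pyridine, THF, 0 °C → rt, dark
Reagents that add atoms: none
Why: Fluoride-mediated cleavage of the tertiary trimethylsilyl and secondary triethylsilyl ethers under buffered conditions should spare the butenolide, the polyene and the tertiary allylic alcohol.

**Compound list**

1 | methyl 3-methyl-2-oxobutanoate | COC(=O)C(=O)C(C)C | starting material
2 | 3-bromo-2-methylprop-1-ene | CC(=C)CBr | starting material
3 | lithium enolate of 1 (lithium 1-methoxy-3-methyl-1-oxobut-2-en-2-olate) | COC(=O)C(O[Li])=C(C)C | intermediate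
4 | methyl 3,3,5-trimethyl-2-oxohex-5-enoate | COC(=O)C(=O)C(C)(C)CC(C)=C | intermediate
5 | ethynyltrimethylsilane | C#C[Si](C)(C)C | starting material
6 | methyl (2S)-2-hydroxy-3,3,5-trimethyl-2-[(trimethylsilyl)ethynyl]hex-5-enoate | C[Si](C)(C)C#C[C@](O)(C(=O)OC)C(C)(C)CC(C)=C | intermediate
7 | methyl (2S)-2-ethynyl-2-hydroxy-3,3,5-trimethylhex-5-enoate | C#C[C@](O)(C(=O)OC)C(C)(C)CC(C)=C | intermediate
8 | methyl (2S)-2-ethynyl-3,3,5-trimethyl-2-[(trimethylsilyl)oxy]hex-5-enoate | C#C[C@](O[Si](C)(C)C)(C(=O)OC)C(C)(C)CC(C)=C | intermediate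
9 | ozonide of 8: methyl (2S)-2-ethynyl-3,3-dimethyl-4-(3-methyl-1,2,4-trioxolan-3-yl)-2-[(trimethylsilyl)oxy]butanoate | C#C[C@](O[Si](C)(C)C)(C(=O)OC)C(C)(C)CC1(C)OCOO1 | intermediate
10 | methyl (2S)-2-ethynyl-3,3-dimethyl-5-oxo-2-[(trimethylsilyl)oxy]hexanoate | C#C[C@](O[Si](C)(C)C)(C(=O)OC)C(C)(C)CC(C)=O | intermediate
11 | triethylsilane | CC[SiH](CC)CC | starting material
12 | methyl (2R)-3,3-dimethyl-5-oxo-2-[(E)-2-(triethylsilyl)ethenyl]-2-[(trimethylsilyl)oxy]hexanoate | CC[Si](CC)(CC)/C=C/[C@](O[Si](C)(C)C)(C(=O)OC)C(C)(C)CC(C)=O | intermediate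
13 | terminal lithium enolate of 12 | CC[Si](CC)(CC)/C=C/[C@](O[Si](C)(C)C)(C(=O)OC)C(C)(C)CC(=C)O[Li] | intermediate
14 | methyl (2R)-5-[(tert-butyldimethylsilyl)oxy]-3,3-dimethyl-2-[(E)-2-(triethylsilyl)ethenyl]-2-[(trimethylsilyl)oxy]hex-5-enoate | CC[Si](CC)(CC)/C=C/[C@](O[Si](C)(C)C)(C(=O)OC)C(C)(C)CC(=C)O[Si](C)(C)C(C)(C)C | intermediate
15 | lithium enolate of the 1-(trimethylsilyl) derivative of 16 | CC[Si](CC)(CC)/C=C/[C@](O[Si](C)(C)C)(C(O[Li])=C[Si](C)(C)C)C(C)(C)CC(=C)O[Si](C)(C)C(C)(C)C | intermediate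
16 | (3R)-6-[(tert-butyldimethylsilyl)oxy]-4,4-dimethyl-3-[(E)-2-(triethylsilyl)ethenyl]-3-[(trimethylsilyl)oxy]hept-6-en-2-one (key-step precursor) | CC[Si](CC)(CC)/C=C/[C@](O[Si](C)(C)C)(C(C)=O)C(C)(C)CC(=C)O[Si](C)(C)C(C)(C)C | intermediate
17 | difluoroboron aldolate of 18 (O–BF2 at C5) | CC[Si](CC)(CC)/C=C/[C@@]1(O[Si](C)(C)C)C(C)(C)CC(=O)C[C@@]1(C)OB(F)F | intermediate
18 | (3R,4R)-3-hydroxy-3,5,5-trimethyl-4-[(E)-2-(triethylsilyl)ethenyl]-4-[(trimethylsilyl)oxy]cyclohexan-1-one (key-step product) | CC[Si](CC)(CC)/C=C/[C@@]1(O[Si](C)(C)C)C(C)(C)CC(=O)C[C@@]1(C)O | intermediate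
19 | C5 diacetoxyboryl ether of 20 | CC[Si](CC)(CC)/C=C/[C@@]1(O[Si](C)(C)C)C(C)(C)C[C@H](O)C[C@@]1(C)OB(OC(C)=O)OC(C)=O | intermediate
20 | (1S,3R,4R)-3,5,5-trimethyl-4-[(E)-2-(triethylsilyl)ethenyl]-4-[(trimethylsilyl)oxy]cyclohexane-1,3-diol | CC[Si](CC)(CC)/C=C/[C@@]1(O[Si](C)(C)C)C(C)(C)C[C@H](O)C[C@@]1(C)O | intermediate
21 | (1S,3R,4R)-4-[(E)-2-iodoethenyl]-3,5,5-trimethyl-4-[(trimethylsilyl)oxy]cyclohexane-1,3-diol | I/C=C/[C@@]1(O[Si](C)(C)C)C(C)(C)C[C@H](O)C[C@@]1(C)O | intermediate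
22 | (1S,3R,4R)-3,5,5-trimethyl-4-[(trimethylsilyl)oxy]-4-[(E)-2-(trimethylstannyl)ethenyl]cyclohexane-1,3-diol | C[Sn](C)(C)/C=C/[C@@]1(O[Si](C)(C)C)C(C)(C)C[C@H](O)C[C@@]1(C)O | intermediate
23 | (4R,6R)-4-hydroxy-2,2,6-trimethylcyclohexan-1-one | CC1(C)C[C@H](O)C[C@@H](C)C1=O | starting material
24 | (4R,6R)-2,2,6-trimethyl-4-[(triethylsilyl)oxy]cyclohexan-1-one | CC1(C)C[C@H](O[Si](CC)(CC)CC)C[C@@H](C)C1=O | intermediate
25 | lithium enolate of 24 | CC1=C(O[Li])C(C)(C)C[C@H](O[Si](CC)(CC)CC)C1 | intermediate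
26 | (4R)-2,6,6-trimethyl-4-[(triethylsilyl)oxy]cyclohex-1-en-1-yl trifluoromethanesulfonate | CC1=C(OS(=O)(=O)C(F)(F)F)C(C)(C)C[C@H](O[Si](CC)(CC)CC)C1 | intermediate
27 | (2E)-3-methylpent-2-en-4-yn-1-ol | C#C/C(C)=C/CO | starting material
28 | (2E)-3-methyl-5-{(4R)-2,6,6-trimethyl-4-[(triethylsilyl)oxy]cyclohex-1-en-1-yl}pent-2-en-4-yn-1-ol | CC1=C(C#C/C(C)=C/CO)C(C)(C)C[C@H](O[Si](CC)(CC)CC)C1 | intermediate
29 | (2E)-3-methyl-5-{(4R)-2,6,6-trimethyl-4-[(triethylsilyl)oxy]cyclohex-1-en-1-yl}pent-2-en-4-ynal | CC1=C(C#C/C(C)=C/C=O)C(C)(C)C[C@H](O[Si](CC)(CC)CC)C1 | intermediate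
30 | triethyl{[(1R)-4-[(3E,5E)-6-iodo-3-methylhexa-3,5-dien-1-yn-1-yl]-3,5,5-trimethylcyclohex-3-en-1-yl]oxy}silane | CC1=C(C#C/C(C)=C/C=C/I)C(C)(C)C[C@H](O[Si](CC)(CC)CC)C1 | intermediate
31 | (E)-1,2-bis(tributylstannyl)ethene | CCCC[Sn](CCCC)(CCCC)/C=C/[Sn](CCCC)(CCCC)CCCC | starting material
32 | tributyl[(1E,3E,5E)-6-methyl-8-{(4R)-2,6,6-trimethyl-4-[(triethylsilyl)oxy]cyclohex-1-en-1-yl}octa-1,3,5-trien-7-yn-1-yl]stannane | CC1=C(C#C/C(C)=C/C=C/C=C/[Sn](CCCC)(CCCC)CCCC)C(C)(C)C[C@H](O[Si](CC)(CC)CC)C1 | intermediate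
33 | prop-2-yn-1-ol | C#CCO | starting material
34 | dimethyl{[(2E)-3-(dimethylalumanyl)-2-methylprop-2-en-1-yl]oxy}alumane | C[Al](C)OC/C(C)=C/[Al](C)C | intermediate
35 | (2E)-3-iodo-2-methylprop-2-en-1-ol | OC/C(C)=C/I | intermediate
36 | (2E)-3-iodo-2-methylprop-2-enal | O=C/C(C)=C/I | intermediate
37 | 3-bromofuran-2(5H)-one | O=C1OCC=C1Br | starting material
38 | 3-bromo-2-[(tert-butyldimethylsilyl)oxy]furan | CC(C)(C)[Si](C)(C)Oc1occc1Br | intermediate
39 | 3-bromo-5-[(2E)-1-[(tert-butyldimethylsilyl)oxy]-3-iodo-2-methylprop-2-en-1-yl]furan-2(5H)-one (diastereomer mixture) | CC(C)(C)[Si](C)(C)OC(/C(C)=C/I)C1C=C(Br)C(=O)O1 | intermediate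
40 | (5Z)-3-bromo-5-[(2E)-3-iodo-2-methylprop-2-en-1-ylidene]furan-2(5H)-one | I/C=C(C)/C=C1C=C(Br)C(=O)O/1 | intermediate
41 | (5Z)-3-bromo-5-[(2E,4E,6E,8E)-2,9-dimethyl-11-{(4R)-2,6,6-trimethyl-4-[(triethylsilyl)oxy]cyclohex-1-en-1-yl}undeca-2,4,6,8-tetraen-10-yn-1-ylidene]furan-2(5H)-one | CC1=C(C#C/C(C)=C/C=C/C=C/C=C(C)/C=C2C=C(Br)C(=O)O/2)C(C)(C)C[C@H](O[Si](CC)(CC)CC)C1 | intermediate
42 | target carrying a trimethylsilyl ether at C6 of ring B and a triethylsilyl ether on ring A | CC1=C(C#C/C(C)=C/C=C/C=C/C=C(C)/C=C2C=C(/C=C/[C@@]3(O[Si](C)(C)C)C(C)(C)C[C@H](O)C[C@@]3(C)O)C(=O)O/2)C(C)(C)C[C@H](O[Si](CC)(CC)CC)C1 | intermediate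
43 | (5Z)-5-[(2E,4E,6E,8E)-11-[(4R)-4-hydroxy-2,6,6-trimethylcyclohex-1-en-1-yl]-2,9-dimethylundeca-2,4,6,8-tetraen-10-yn-1-ylidene]-3-[(E)-2-[(1R,2R,4S)-1,2,4-trihydroxy-2,6,6-trimethylcyclohexyl]ethenyl]furan-2(5H)-one | CC1=C(C#C/C(C)=C/C=C/C=C/C=C(C)/C=C2C=C(/C=C/[C@@]3(O)C(C)(C)C[C@H](O)C[C@@]3(C)O)C(=O)O/2)C(C)(C)C[C@H](O)C1 | target

**Step count and risk**

Total step count: 24. Longest linear sequence: 14 steps (steps 1–12, then 23 and 24).

Steps most likely to fail:

1. Step 9 could suffer from insufficient facial discrimination at C5 (a boat-like or gauche-dipole closure competing with the anti-dipole chair) or from silyl loss before cyclisation. The fallback sets the C5 oxygen by epoxidation and does not rely on aldol facial control. It sets out from 16: the same BF3·OEt2 closure is run and the crude ketol, whatever its composition at C5 (18 together with the C5-epimeric ketol F1), is mesylated and eliminated (MeSO2Cl, Et3N, CH2Cl2, 0 °C; then DBU) to the single enone F2. Nucleophilic epoxidation (t-BuOOH, DBU, CH2Cl2; Weitz–Scheffer type) is expected to deliver oxygen to C5 anti to the C6 silyloxy group and give epoxy ketone F3. Reductive cleavage of the Cα–O bond (PhSeSePh, NaBH4, AcOH, EtOH) then gives the β-hydroxy ketone and rejoins the route at 18.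

2. Step 2 could show slow turnover at the congested ketone and erosion of enantioselectivity. The fallback replaces asymmetric catalysis by resolution. It sets out from 4: the lithium acetylide of 5 (n-BuLi, THF, −78 °C) adds to the ketone to give racemic adduct F4, and LiOH in aqueous THF/MeOH at 60 °C removes the C-silyl group and hydrolyses the ester to racemic hydroxy acid F5. Crystallisation of its salt with whichever antipode of 1-phenylethylamine gives the less soluble salt, followed by acidification, gives the (S)-acid F6, and Me3SiCHN2 in PhMe/MeOH re-forms the methyl ester, rejoining the route at 7.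

3. Step 8 could fail through sluggish addition to the shielded ester or cleavage of the enol silane by the organolithium. The fallback reaches the ketone by stepwise redox adjustment. It sets out from 14: i-Bu2AlH (CH2Cl2, −78 °C) gives aldehyde F7, MeMgBr (Et2O, −78 °C) gives secondary alcohol F8 as a mixture of carbinol epimers, and oxidation with Pr4NRuO4 (cat.) and N-methylmorpholine N-oxide over molecular sieves, which is non-acidic and should spare the silyl enol ether, rejoins the route at 16.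

**Further compounds**

F1 | step 9 | (3S,4R)-3-hydroxy-3,5,5-trimethyl-4-[(E)-2-(triethylsilyl)ethenyl]-4-[(trimethylsilyl)oxy]cyclohexan-1-one (C5 epimer of 18) | CC[Si](CC)(CC)/C=C/[C@@]1(O[Si](C)(C)C)C(C)(C)CC(=O)C[C@]1(C)O
F2 | step 9 | (4R)-3,5,5-trimethyl-4-[(E)-2-(triethylsilyl)ethenyl]-4-[(trimethylsilyl)oxy]cyclohex-2-en-1-one | CC[Si](CC)(CC)/C=C/[C@@]1(O[Si](C)(C)C)C(C)(C)CC(=O)C=C1C
F3 | step 9 | (1S,5R,6R)-4,4,6-trimethyl-5-[(E)-2-(triethylsilyl)ethenyl]-5-[(trimethylsilyl)oxy]-7-oxabicyclo[4.1.0]heptan-2-one | CC[Si](CC)(CC)/C=C/[C@@]1(O[Si](C)(C)C)C(C)(C)CC(=O)[C@@H]2[C@@]1(C)O2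
F4 | step 2 | racemic methyl 2-hydroxy-3,3,5-trimethyl-2-[(trimethylsilyl)ethynyl]hex-5-enoate | C[Si](C)(C)C#CC(O)(C(=O)OC)C(C)(C)CC(C)=C
F5 | step 2 | racemic 2-ethynyl-2-hydroxy-3,3,5-trimethylhex-5-enoic acid | C#CC(O)(C(=O)O)C(C)(C)CC(C)=C
F6 | step 2 | (2S)-2-ethynyl-2-hydroxy-3,3,5-trimethylhex-5-enoic acid | C#C[C@](O)(C(=O)O)C(C)(C)CC(C)=C
F7 | step 8 | (2R)-5-[(tert-butyldimethylsilyl)oxy]-3,3-dimethyl-2-[(E)-2-(triethylsilyl)ethenyl]-2-[(trimethylsilyl)oxy]hex-5-enal | CC[Si](CC)(CC)/C=C/[C@](O[Si](C)(C)C)(C=O)C(C)(C)CC(=C)O[Si](C)(C)C(C)(C)C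
F8 | step 8 | (3R)-6-[(tert-butyldimethylsilyl)oxy]-4,4-dimethyl-3-[(E)-2-(triethylsilyl)ethenyl]-3-[(trimethylsilyl)oxy]hept-6-en-2-ol (both C2 epimers) | CC[Si](CC)(CC)/C=C/[C@](O[Si](C)(C)C)(C(C)O)C(C)(C)CC(=C)O[Si](C)(C)C(C)(C)C
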